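Slowness shows in the product of the earlier runs, which keeps climbing across the readings while the dissolved substrate levels off; the solid reagent is never read.

| flask | solid substrate | solid reagent | remark | time |
|---|---|---|---|---|
| winter | 0.40 M | 0.47 equiv | run made earlier |  |
| dusk | 0.40 M | 1 equiv | run made earlier |  |
| summer | 0.60 M | 0.70 equiv | run made earlier |  |
| flask | 0.40 M | 0.700 equiv |  | 10 min |

| run | time / min | product / % | dissolved substrate / % |
|---|---|---|---|
| winter | 2.00 | 3.1 | 52.9 |
| winter | 4.00 | 3.7 | 68.7 |
| winter | 6.00 | 6.0 | 69.4 |
| winter | 8.00 | 14.0 | 72.8 |
| winter | 10.0 | 14.7 | 74.7 |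
| dusk | 0.833 | 0 | 30.9 |
| dusk | 1.50 | 1.4 | 46.1 |
| dusk | 3.00 | 2.7 | 61.6 |
| dusk | 5.00 | 8.6 | 69.4 |
| dusk | 10.0 | 16.5 | 71.4 |
| summer | 0.833 | 0.6 | 20.0 |
| summer | 2.50 | 0 | 39.2 |
| summer | 5.00 | 4.2 | 46.6 |
| summer | 8.00 | 6.6 | 48.5 |
| summer | 10.0 | 10.5 | 47.2 |

(each reading ± 1 percentage point)

- as a solid, counted per litre of solution: solid substrate, solid reagent
- at the start none of the solid substrate is in solution
- at the start none of the solid reagent is in solution
- dissolved substrate means what is dissolved; the solid is not counted in it

- product at 10 min, in percent of the solid substrate charged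
- concentration of dissolved substrate in solution at 10 min, in percent of saturation

Per litre, winter, dusk and summer end with 0.0588 M, 0.0660 M and 0.0630 M of product, and we call their mean q = 0.0626 M. That is an average use of dissolved substrate of about 0.00626 M min⁻¹, while the dusk solution first fills at F = 0.148 M min⁻¹, far faster than that use. So we let the dissolving of the solid substrate keep up and reckon with the ceiling, the most dissolved substrate a litre holds beside solid, read as the mean of the late readings: S = 0.289 M.

The summer run has nearly the flask's recipe, the same 0.70 equiv, yet shows dissolved substrate at 47.2%. Both charges stand above S , so we expect both solutions near the same molarity, and the percentages part through the divisor: for the flask S/0.40 M gives 72.2%. Product per litre should carry over likewise, so we reckon q/0.40 M = 15.7% for the flask. In a quasi-steady state, with A the dissolved substrate and k the dissolving coefficient, inflow k(S − A) equals the use and F is about kS, so A/S = 95.8%.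

The forecast differs slightly: 15.5% and 97%, with the ground “Rate therefore barely depends on reagent or solid loading”.

The flask ran by these steps:

    solid substrate ⇌ dissolved substrate, rate k1*(cs1 - [dissolved substrate]) while solid is left; crystals form when [dissolved substrate] > cs1 (solubility = 0.300 M, k = 0.0107 s⁻¹)
    dissolved substrate + partner → product (k = 0.00415 M⁻¹ s⁻¹)
    2 partner → homo dimer (k = 0.00440 M⁻¹ s⁻¹)
    solid reagent ⇌ partner, rate k4*(cs4 - [partner]) while solid is left; crystals form when [partner] > cs4 (solubility = 0.190 M, k = 0.00529 s⁻¹)

The flask gives 17.5% of product, with dissolved substrate at 95.1% of saturation. At 10.0 min its dissolved substrate is made 1.01 times faster than it is used up, each step taken net. S over the charge said 72.2%, and the flask holds dissolved substrate at 71.3%. For the neighbour flask with 0.10 M of solid substrate, S is 2.89 times the charge, and that flask ends with solid substrate at 0% and dissolved substrate at 88.0%.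

Readings and results are simulated with constants of no real substance; scatter was added.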